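## Retrosynthetic overview
1. Briarane numbering is used (C1 quaternary, C2–C9 chain of the ten-membered ring, C10–C14 rest of the cyclohexane, C17–C19 lactone). Enabling feature: on the cyclohexane ring C1/C10/C11/C12/C13/C14, the C10–C9 bond, the C11 methyl group and the C12 oxygen all lie on one face. If O12 is replaced by a bond C12–C8, then C8–C9–C10–C11–C12 becomes a cyclopentene bridged by C13–C14(=O)–C1, which is a bicyclo[3.2.1]oct-6-en-3-one.
2. That bicycle is the (4+3) adduct of a 5-methylcyclopentadiene (C12=C8(OSi)–C9=C10, with C11 as the sp3 carbon, made from one bought stereocentre) and an oxyallyl cation (C13–C14–C1). Bonds C12–C13 and C1–C10 form together in step 3.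
3. The chloride that the cation leaves on C1 marks the enolate that takes up C2 and makes C1 quaternary. C14 and C2 follow by substrate and catalyst control. Baeyer–Villiger oxidation then turns the temporary C8–C12 bond into O12 with retention and frees C8/C9.
4. The remaining centres are relayed along the chain: C9 by enolate oxidation, C7 by Felkin–Anh ylide epoxidation and SN2 opening, and C8 and C17 by samarium Reformatsky lactonisation.
5. Ring order: cyclohexane (inside the temporary bicycle), then γ-lactone, then ten-membered ring (Nozaki–Hiyama–Kishi, C4–C5), then the acetates, with O12 freed last.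

Key step: step 3

Assumption: the (S) enantiomer of silyloxy enone 1 and dichloro ketone 5 are taken as purchasable, and 7 is drawn as one C1 epimer because step 4 flattens that centre, so a mixture there does no harm.

## Route

Step 1
Reactants: 1 (S)-4-(tert-butyldimethylsilyloxy)cyclopent-2-en-1-one
Product: 3 (S)-4-methylcyclopent-2-en-1-one, via conjugate adduct 2 (not isolated)
Conditions: Me2CuLi (MeLi, CuI), Et2O, −78 °C; aq NH4Cl; crude, DBU, CH2Cl2, 0 °C
Reagents that add atoms: lithium dimethylcuprate, [Li+].C[Cu-]C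
Why: Gilman cuprate 1,4-addition takes place anti to the silyloxy group and sets the future C11 methyl centre, and DBU then expels silanolate by E1cB elimination, which moves the enone to the other side of the ring.

Step 2
Reactants: 3 (S)-4-methylcyclopent-2-en-1-one
Product: 4 (R)-5-methyl-2-(triisopropylsilyloxy)cyclopenta-1,3-diene
Conditions: TIPSOTf, Et3N, Et2O, −78 to −30 °C; cold pentane/aq NaHCO3 work-up, used at once
Reagents that add atoms: triisopropylsilyl triflate, CC(C)[Si](OS(=O)(=O)C(F)(F)F)(C(C)C)C(C)C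
Why: Soft enolisation (silyl triflate/amine) of a cyclopent-2-enone removes an α′ proton and gives the cross-conjugated 2-silyloxydiene without touching the stereocentre, and the 1,5-hydrogen shift is slow at this temperature.

Step 3
Reactants: 4 (R)-5-methyl-2-(triisopropylsilyloxy)cyclopenta-1,3-diene; 5 3,3-dichlorobutan-2-one
Product: 7 2-chloro-2,8-dimethyl-6-(triisopropylsilyloxy)bicyclo[3.2.1]oct-6-en-3-one (8-methyl syn to the enol ether bridge, Cl drawn exo), via oxyallyl cation 6 (not isolated)
Conditions: CF3CH2ONa, slow addition of 5, CF3CH2OH–Et2O, −20 to 0 °C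
Reagents that add atoms: none
Why: Trifluoroethoxide removes a methyl proton of 5 and the ionising solvent pulls off one chloride, which gives the chlorine- and methyl-stabilised 2-oxyallyl cation 6 (C13–C14–C1, 2π), and this adds across the termini C12 and C10 of the s-cis-locked 4π diene 4; the closest known reaction type is the (4+3) cycloaddition of oxyallyl cations from α-halo and α,α-dihalo ketones to cyclopentadienes in fluorinated alcohols. Ring closure: the seven-membered ring C1–C14–C13–C12–C8–C9–C10 closes intermolecularly in one suprafacial, asynchronous event (in the stepwise limit C12–C13 first, then enolate carbon C1 onto the siloxyallyl cation terminus C10), and because C11 already spans C10 and C12 the cyclohexanone ring C1/C10/C11/C12/C13/C14 of the target is closed by the same two bonds. C10 and C12: the cation can reach the diene only on the face anti to the C11 methyl group, so both new bonds are trans to that methyl on the five-membered ring, which is the all-cis C9/C20/C8 (later O12) array on the six-membered ring, and the absolute configuration comes from the single bought stereocentre. C1 is formed as a tertiary chloride whose configuration (compact or extended approach) does not matter, since step 4 turns it into a planar enolate. Regioselectivity is required and should follow from polarity and size: the enol ether terminus C12 carries the largest HOMO coefficient and bonds ahead to the unhindered CH2 terminus, while the charge stays on the Cl/CH3-substituted carbon and on the siloxyallyl unit until these join at C10. Periselectivity ((4+3) against (3+2) closure at C8 or at oxygen, or simple alkylation) is secured by the locked s-cis diene and by the bulky triisopropylsilyl group, which shields C8 and resists desilylation, and a temperature of 0 °C or below keeps the 1,5-hydrogen shift of 4 slow.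

Step 4
Reactants: 7 chloro ketone
Product: 9 2-exo-(hydroxymethyl)-2,8-dimethyl-6-(triisopropylsilyloxy)bicyclo[3.2.1]oct-6-en-3-one (C2 α, C15 methyl β at C1), via samarium enolate 8 (not isolated)
Conditions: SmI2 (2.2 equiv), THF, −78 °C; then CH2O (monomer in THF), −78 to −40 °C
Reagents that add atoms: formaldehyde, C=O
Why: Two-electron reduction of the tertiary α-chloro ketone (samarium Reformatsky-type reaction) gives only the C1=C14 enolate, and the aldol addition to formaldehyde occurs on the exo face away from the C8=C9 bridge (axial attack, as for tropinone-type enolates), which sets the quaternary C1.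

Step 5
Reactants: 9 hydroxymethyl ketone
Product: 10 (14S)-diol (equatorial 14α-OH, cis to C2)
Conditions: SmI2 (2.5 equiv), H2O, Et3N, THF, 0 °C
Reagents that add atoms: none
Why: Ketyl (single-electron) reduction with SmI2–water–amine should give the more stable equatorial alcohol of the bicyclo[3.2.1]octan-3-one, the opposite of the axial alcohol that bulky hydrides deliver by exo attack.

Step 6
Reactants: 10 diol
Product: 11 (2R,14S)-homoallylic diol
Conditions: allyl acetate, [Ir(cod)Cl]2, (R)-BINAP (ligand antipode chosen for Re-face transfer), 4-chloro-3-nitrobenzoic acid, Cs2CO3 (20 mol %), THF, 100 °C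
Reagents that add atoms: allyl acetate, C=CCOC(C)=O
Why: The iridium-catalysed transfer-hydrogenative carbonyl allylation (Krische allylation) dehydrogenates only the primary neopentyl alcohol, and the chiral π-allyl iridium complex adds to the Re face of the transient aldehyde to set (2R) by catalyst control.

Step 7
Reactants: 11 homoallylic diol
Product: 12 C2/C14 acetonide
Conditions: Me2C(OMe)2, PPTS (cat.), CH2Cl2, rt
Reagents that add atoms: 2,2-dimethoxypropane, COC(C)(C)OC
Why: Acid-catalysed transketalisation is favourable because the 2,14-syn-1,3-diol gives a chair dioxane with C3 and C13 equatorial, and the triisopropylsilyl enol ether tolerates the weak acid.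

Step 8
Reactants: 12 acetonide
Product: 13 bicyclo[3.2.1]octan-6-one (C8 ketone)
Conditions: HF·pyridine, pyridine–THF, 0 °C
Reagents that add atoms: none
Why: Fluoride-induced protodesilylation of the silyl enol ether unmasks the C8 ketone and creates no stereocentre because C9 becomes CH2.

Step 9
Reactants: 13 ketone
Product: 14 δ-lactone (2-oxabicyclo[3.3.1]nonan-3-one, C12–O–C8(=O)–C9H2–C10)
Conditions: TMSOOTMS, TMSOTf (10 mol %), CH2Cl2, −40 °C
Reagents that add atoms: bis(trimethylsilyl) peroxide, C[Si](C)(C)OO[Si](C)(C)C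
Why: In the Baeyer–Villiger oxidation the more substituted bridgehead carbon C12 migrates with retention, so the temporary C8–C12 bond becomes the 12β oxygen, and the silyl peroxide variant leaves the terminal alkene untouched.

Step 10
Reactants: 14 lactone
Product: 15 hydroxy Weinreb amide (free 12-OH)
Conditions: MeNH(OMe)·HCl, i-PrMgCl, THF, −20 to 0 °C
Reagents that add atoms: N,O-dimethylhydroxylamine hydrochloride, CNOC.Cl
Why: Aminolysis of the lactone by the magnesium amide (Weinreb amide formation) opens the temporary ring and exposes 12-OH as the only free hydroxyl group.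

Step 11
Reactants: 15 hydroxy amide
Product: 16 12-O-triisopropylsilyl ether
Conditions: TIPSOTf, 2,6-lutidine, CH2Cl2, 0 °C
Reagents that add atoms: triisopropylsilyl triflate, CC(C)[Si](OS(=O)(=O)C(F)(F)F)(C(C)C)C(C)C
Why: Silylation with the triflate gives O12 the one robust group that outlasts all later steps, so that this oxygen alone stays unacetylated.

Step 12
Reactants: 16 amide
Product: 17 (9R)-α-hydroxy amide
Conditions: KHMDS, THF, −78 °C; 2-(phenylsulfonyl)-3-phenyloxaziridine; aq NH4Cl
Reagents that add atoms: 2-(phenylsulfonyl)-3-phenyloxaziridine, O=S(=O)(c1ccccc1)N1OC1c1ccccc1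
Why: In the Davis oxidation of the (Z)-amide enolate, allylic 1,3-strain places H10 in the enolate plane, so the oxaziridine attacks anti to the quaternary C1 branch and sets (9R).

Step 13
Reactants: 17 hydroxy amide
Product: 18 9-O-triethylsilyl ether
Conditions: TESCl, imidazole, DMF, 0 °C
Reagents that add atoms: chlorotriethylsilane, CC[Si](Cl)(CC)CC
Why: Standard silylation installs a non-chelating group that is far more acid-labile than the triisopropylsilyl ether on O12.

Step 14
Reactants: 18 amide
Product: 19 α-silyloxy aldehyde (C8 aldehyde)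
Conditions: DIBAL-H, THF, −78 °C; Rochelle salt
Reagents that add atoms: none
Why: Hydride reduction of a Weinreb amide stops at the chelated hemiaminal, which gives the aldehyde only on work-up, so C9 is not epimerised.

Step 15
Reactants: 20 but-2-yn-1-ol
Product: 21 (Z)-3-iodobut-2-en-1-ol
Conditions: Red-Al, THF, 0 °C to rt; then I2, −78 °C
Reagents that add atoms: iodine, II
Why: Hydroxyl-directed trans-hydroalumination of the propargylic alcohol followed by iodinolysis with retention places iodine cis to the carbinol carbon, which is the geometry of the C5=C6 bond.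

Step 16
Reactants: 21 (Z)-3-iodobut-2-en-1-ol
Product: 22 (Z)-1-bromo-3-iodobut-2-ene
Conditions: CBr4, PPh3, CH2Cl2, 0 °C
Reagents that add atoms: carbon tetrabromide, BrC(Br)(Br)Br
Why: The Appel reaction converts the primary allylic alcohol into the bromide under neutral conditions without changing the alkene geometry.

Step 17
Reactants: 22 (Z)-1-bromo-3-iodobut-2-ene
Product: 23 1-[(Z)-3-iodobut-2-enyl]tetrahydrothiophenium bromide
Conditions: tetrahydrothiophene, acetone, rt
Reagents that add atoms: tetrahydrothiophene, C1CCSC1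
Why: SN2 alkylation of the sulfide by the allylic bromide gives the crystalline sulfonium salt.

Step 18
Reactants: 19 aldehyde; 23 sulfonium bromide
Product: 25 trans-C7,C8-vinyl epoxide, via sulfonium ylide 24 (not isolated)
Conditions: 23, KHMDS, THF, −78 °C; then 19, −78 to −40 °C
Reagents that add atoms: none
Why: Addition of the semi-stabilised allylic sulfonium ylide to the α-silyloxy aldehyde should follow the polar Felkin–Anh model (attack anti to the C9–O bond), and the anti betaine closes to the trans epoxide (Corey–Chaykovsky-type epoxidation), so C9 fixes C8 and, through the trans geometry, C7.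

Step 19
Reactants: 25 vinyl epoxide
Product: 26 (7S)-7-(2-bromopropanoyloxy)-8-alcohol
Conditions: rac-2-bromopropanoic acid (3 equiv), CH2Cl2, 0 °C to rt
Reagents that add atoms: 2-bromopropanoic acid, CC(Br)C(=O)O
Why: Acid-promoted SN2 opening of the vinyl epoxide at its allylic carbon C7 with inversion gives the (7S) ester oxygen and leaves O8 on C8, while the iodine-bearing, fully substituted C5 disfavours both an allyl cation and SN2′ attack.

Step 20
Reactants: 26 hydroxy ester
Product: 27 α-acyloxy ketone (C8 ketone)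
Conditions: Dess–Martin periodinane, NaHCO3, CH2Cl2, 0 °C
Reagents that add atoms: none
Why: The buffered Dess–Martin oxidation is neutral enough to keep the doubly activated C7–H centre from epimerising or moving the alkene into conjugation.

Step 21
Reactants: 27 keto ester
Product: 29 (7S,8S,17R)-β-hydroxy-γ-lactone, via samarium ester enolate 28 (not isolated)
Conditions: SmI2 (2.1 equiv, slow addition), THF, −78 to −20 °C
Reagents that add atoms: none
Why: In the samarium(II)-mediated intramolecular Reformatsky reaction the C–Br bond is reduced first, and the ester enolate adds 5-(enolexo)-exo-trig to the neighbouring ketone so that the alkenyl group on C7 and the large C9 branch end up trans on the new ring (O8 cis to C6) and the C18 methyl group turns away from the C9 branch.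

Step 22
Reactants: 29 hydroxy lactone
Product: 31 C4 aldehyde, via terminal diol 30 (not isolated)
Conditions: OsO4 (2 mol %), NaIO4, 2,6-lutidine, dioxane–H2O, rt
Reagents that add atoms: osmium tetroxide (oxygen carrier), O=[Os](=O)(=O)=O; sodium periodate (terminal oxidant), [Na+].[O-]I(=O)(=O)=O
Why: The Lemieux–Johnson cleavage picks the unhindered monosubstituted alkene over the iodine-deactivated, trisubstituted C5=C6 bond.

Step 23
Reactants: 31 iodo aldehyde
Product: 32 ten-membered (4R)-allylic alcohol
Conditions: CrCl2 (10 equiv), NiCl2 (1 mol %), DMSO–THF, 2 mM, rt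
Reagents that add atoms: none
Why: In the Nozaki–Hiyama–Kishi reaction nickel inserts into the alkenyl iodide with retention of the Z geometry, and the alkenylchromium adds intramolecularly to the unhindered C4 aldehyde, whose outer face in the pre-organised chain (anchored at C1, C10 and the lactone) should give the 4R alcohol anti to O2.

Step 24
Reactants: 32 macrocycle
Product: 33 2,4,8,9,14-pentaol 12-O-triisopropylsilyl ether
Conditions: AcOH–THF–H2O 3:1:1, 40 °C
Reagents that add atoms: none
Why: Mild acid hydrolysis removes the acetonide and the triethylsilyl ether together, while the hindered triisopropylsilyl ether, the lactone and the allylic alcohol persist.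

Step 25
Reactants: 33 pentaol
Product: 34 2,4,9,14-tetraacetate
Conditions: Ac2O, pyridine, DMAP (cat.), CH2Cl2, rt
Reagents that add atoms: acetic anhydride, CC(=O)OC(C)=O
Why: DMAP-catalysed acetylation esterifies the four secondary alcohols, whereas the tertiary, flanked 8-OH is too hindered to react at room temperature.

Step 26
Reactants: 34 tetraacetate
Product: 35 CNP0183630.2
Conditions: HF·pyridine, pyridine–THF, 0 °C to rt
Reagents that add atoms: none
Why: Buffered fluoride desilylation frees 12-OH without touching acetates or lactone, and acetyl migration is not expected because O12 (β) and O14 (α) are trans-1,3.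

## Compound list
1 | (S)-4-(tert-butyldimethylsilyloxy)cyclopent-2-en-1-one | O=C1C=C[C@@H](O[Si](C)(C)C(C)(C)C)C1 | starting material
2 | (3S,4S)-4-(tert-butyldimethylsilyloxy)-3-methylcyclopentan-1-one | O=C1C[C@H](C)[C@@H](O[Si](C)(C)C(C)(C)C)C1 | intermediate
3 | (S)-4-methylcyclopent-2-en-1-one | O=C1C=C[C@@H](C)C1 | intermediate
4 | (R)-5-methyl-2-(triisopropylsilyloxy)cyclopenta-1,3-diene | C[C@@H]1C=CC(O[Si](C(C)C)(C(C)C)C(C)C)=C1 | intermediate
5 | 3,3-dichlorobutan-2-one | CC(=O)C(C)(Cl)Cl | starting material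
6 | 1-chloro-1-methyl-2-oxidoallyl cation | [CH2+]C([O-])=C(C)Cl | intermediate
7 | 2-chloro-2,8-dimethyl-6-(triisopropylsilyloxy)bicyclo[3.2.1]oct-6-en-3-one | C[C@]1(Cl)C(=O)C[C@@H]2C(O[Si](C(C)C)(C(C)C)C(C)C)=C[C@H]1[C@H]2C | intermediate
8 | samarium(III) C1=C14 enolate | CC1=C(O[Sm](I)I)C[C@@H]2C(O[Si](C(C)C)(C(C)C)C(C)C)=C[C@H]1[C@H]2C | intermediate
9 | 2-exo-hydroxymethyl ketone | C[C@]1(CO)C(=O)C[C@@H]2C(O[Si](C(C)C)(C(C)C)C(C)C)=C[C@H]1[C@H]2C | intermediate
10 | (14S)-diol | C[C@]1(CO)[C@@H](O)C[C@@H]2C(O[Si](C(C)C)(C(C)C)C(C)C)=C[C@H]1[C@H]2C | intermediate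
11 | (2R,14S)-homoallylic diol | C[C@]1([C@H](O)CC=C)[C@@H](O)C[C@@H]2C(O[Si](C(C)C)(C(C)C)C(C)C)=C[C@H]1[C@H]2C | intermediate
12 | C2/C14 acetonide, silyl enol ether | C[C@]1([C@@H](CC=C)OC(C)(C)O2)[C@@H]2C[C@@H]3C(O[Si](C(C)C)(C(C)C)C(C)C)=C[C@H]1[C@H]3C | intermediate
13 | C8 ketone | C[C@]1([C@@H](CC=C)OC(C)(C)O2)[C@@H]2C[C@@H]3C(=O)C[C@H]1[C@H]3C | intermediate
14 | δ-lactone | C[C@]1([C@@H](CC=C)OC(C)(C)O2)[C@@H]2C[C@@H]3OC(=O)C[C@H]1[C@H]3C | intermediate
15 | hydroxy Weinreb amide | C[C@]1([C@@H](CC=C)OC(C)(C)O2)[C@@H]2C[C@H](O)[C@H](C)[C@@H]1CC(=O)N(C)OC | intermediate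
16 | 12-O-TIPS Weinreb amide | C[C@]1([C@@H](CC=C)OC(C)(C)O2)[C@@H]2C[C@H](O[Si](C(C)C)(C(C)C)C(C)C)[C@H](C)[C@@H]1CC(=O)N(C)OC | intermediate
17 | (9R)-hydroxy amide | C[C@]1([C@@H](CC=C)OC(C)(C)O2)[C@@H]2C[C@H](O[Si](C(C)C)(C(C)C)C(C)C)[C@H](C)[C@@H]1[C@@H](O)C(=O)N(C)OC | intermediate
18 | 9-O-TES amide | C[C@]1([C@@H](CC=C)OC(C)(C)O2)[C@@H]2C[C@H](O[Si](C(C)C)(C(C)C)C(C)C)[C@H](C)[C@@H]1[C@@H](O[Si](CC)(CC)CC)C(=O)N(C)OC | intermediate
19 | C8 aldehyde | C[C@]1([C@@H](CC=C)OC(C)(C)O2)[C@@H]2C[C@H](O[Si](C(C)C)(C(C)C)C(C)C)[C@H](C)[C@@H]1[C@@H](O[Si](CC)(CC)CC)C=O | intermediate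
20 | but-2-yn-1-ol | CC#CCO | starting material
21 | (Z)-3-iodobut-2-en-1-ol | C/C(I)=C/CO | intermediate
22 | (Z)-1-bromo-3-iodobut-2-ene | C/C(I)=C/CBr | intermediate
23 | 1-[(Z)-3-iodobut-2-enyl]tetrahydrothiophenium bromide | C/C(I)=C/C[S+]1CCCC1.[Br-] | intermediate
24 | allylic sulfonium ylide | C/C(I)=C/[CH-][S+]1CCCC1 | intermediate
25 | trans-C7,C8-vinyl epoxide | C[C@]1([C@@H](CC=C)OC(C)(C)O2)[C@@H]2C[C@H](O[Si](C(C)C)(C(C)C)C(C)C)[C@H](C)[C@@H]1[C@@H](O[Si](CC)(CC)CC)[C@H]3O[C@@H]3/C=C(/C)I | intermediate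
26 | (7S)-2-bromopropanoate, 8-alcohol (bromide centre racemic) | C[C@]1([C@@H](CC=C)OC(C)(C)O2)[C@@H]2C[C@H](O[Si](C(C)C)(C(C)C)C(C)C)[C@H](C)[C@@H]1[C@@H](O[Si](CC)(CC)CC)[C@@H](O)[C@@H](OC(=O)C(C)Br)/C=C(/C)I | intermediate
27 | α-acyloxy ketone | C[C@]1([C@@H](CC=C)OC(C)(C)O2)[C@@H]2C[C@H](O[Si](C(C)C)(C(C)C)C(C)C)[C@H](C)[C@@H]1[C@@H](O[Si](CC)(CC)CC)C(=O)[C@@H](OC(=O)C(C)Br)/C=C(/C)I | intermediate
28 | samarium(III) ester enolate | C[C@]1([C@@H](CC=C)OC(C)(C)O2)[C@@H]2C[C@H](O[Si](C(C)C)(C(C)C)C(C)C)[C@H](C)[C@@H]1[C@@H](O[Si](CC)(CC)CC)C(=O)[C@@H](OC(O[Sm](I)I)=CC)/C=C(/C)I | intermediate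
29 | (7S,8S,17R)-β-hydroxy-γ-lactone | C[C@]1([C@@H](CC=C)OC(C)(C)O2)[C@@H]2C[C@H](O[Si](C(C)C)(C(C)C)C(C)C)[C@H](C)[C@@H]1[C@@H](O[Si](CC)(CC)CC)[C@@]3(O)[C@H](/C=C(/C)I)OC(=O)[C@@H]3C | intermediate
30 | terminal 1,2-diol (both epimers) | C[C@]1([C@@H](CC(O)CO)OC(C)(C)O2)[C@@H]2C[C@H](O[Si](C(C)C)(C(C)C)C(C)C)[C@H](C)[C@@H]1[C@@H](O[Si](CC)(CC)CC)[C@@]3(O)[C@H](/C=C(/C)I)OC(=O)[C@@H]3C | intermediate
31 | C4 aldehyde | C[C@]1([C@@H](CC=O)OC(C)(C)O2)[C@@H]2C[C@H](O[Si](C(C)C)(C(C)C)C(C)C)[C@H](C)[C@@H]1[C@@H](O[Si](CC)(CC)CC)[C@@]3(O)[C@H](/C=C(/C)I)OC(=O)[C@@H]3C | intermediate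
32 | ten-membered (4R)-allylic alcohol | CC1(C)O[C@H]2C[C@H](O[Si](C(C)C)(C(C)C)C(C)C)[C@H](C)[C@@H]3[C@@H](O[Si](CC)(CC)CC)[C@@]4(O)[C@H](/C=C(/C)[C@H](O)C[C@@H](O1)[C@]32C)OC(=O)[C@@H]4C | intermediate
33 | pentaol 12-O-TIPS ether | O[C@H]1C[C@H](O[Si](C(C)C)(C(C)C)C(C)C)[C@H](C)[C@@H]2[C@@H](O)[C@@]3(O)[C@H](/C=C(/C)[C@H](O)C[C@@H](O)[C@]21C)OC(=O)[C@@H]3C | intermediate
34 | 2,4,9,14-tetraacetate 12-O-TIPS ether | CC(=O)O[C@H]1C[C@H](O[Si](C(C)C)(C(C)C)C(C)C)[C@H](C)[C@@H]2[C@@H](OC(C)=O)[C@@]3(O)[C@H](/C=C(/C)[C@H](OC(C)=O)C[C@@H](OC(C)=O)[C@]21C)OC(=O)[C@@H]3C | intermediate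
35 | CNP0183630.2 | CC(=O)O[C@H]1C[C@H](O)[C@H](C)[C@@H]2[C@@H](OC(C)=O)[C@@]3(O)[C@H](/C=C(/C)[C@H](OC(C)=O)C[C@@H](OC(C)=O)[C@]21C)OC(=O)[C@@H]3C | target

Total step count: 26. Longest linear sequence: 23 (steps 1–14 and 18–26).

## Steps most likely to fail

**1. Step 3.** Several processes can defeat the cycloaddition:
- The diene may be lost by 1,5-hydrogen shift or protodesilylation before it is trapped.
- The cation–enolate pair may collapse in the (3+2) sense or stop after the first bond.
- The two termini may pair the wrong way round.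

The fallback runs from 4 to 9 by a carbenoid route without free cations. Diazo transfer (p-acetamidobenzenesulfonyl azide, Et3N) to methyl 3-oxopentanoate gives methyl 2-diazo-3-oxopentanoate F1. TBSOTf/Et3N then gives methyl (Z)-3-(tert-butyldimethylsilyloxy)-2-diazopent-3-enoate F2. Rh2(octanoate)4 decomposes F2 in the presence of 4 (pentane, −40 °C). This is the tandem cyclopropanation/Cope rearrangement, a known formal (4+3) reaction on cyclopentadienes. The carbenoid carbon attacks the enol ether terminus C12 anti to the methyl group and the sigmatropic shift makes C1–C10, giving the bicyclo[3.2.1]octadiene ester F3. Buffered HF·pyridine (−20 °C) frees the β-keto ester F4. Krapcho dealkoxycarbonylation (LiCl, wet DMSO, heat) gives the 2,8-dimethyl ketone F5. Its more substituted potassium enolate (KH, THF, equilibration) is hydroxymethylated with monomeric formaldehyde from the exo face to give 9.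

**2. Step 21.** Three processes are of concern:
- Samarium(II) may cleave the α-acyloxy C7–O bond.
- C7 may epimerise through the dienol.
- The ring may close on the wrong face of the ketone.

The fallback runs from 25 to 29 by a chelation-controlled intermolecular Reformatsky reaction. Formic acid opens 25 at C7 with inversion to the hydroxy formate F6. Dess–Martin oxidation gives the keto formate F7, and KHCO3/MeOH at 0 °C gives the free acyloin F8. An excess of the zinc enolate from ethyl 2-bromopropanoate first forms the five-membered zinc chelate of O7 and O8. It then adds from the side of H7 (Cram chelate, the face that leads to 8S) to give the dihydroxy ester F9. The C7 alkoxide of F9 closes the lactone in the flask to give 29.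

**3. Step 23.** Intermolecular coupling may compete with ring closure, and facial selectivity at the aldehyde may be poor, so that C4 forms as a mixture.

The fallback runs from 32 (as the mixture of C4 epimers) to 33 and sets C4 by hydride delivery instead. Dess–Martin oxidation gives the macrocyclic enone F10. AcOH–THF–H2O removes the acetonide and the triethylsilyl ether to give the enone tetraol F11. The Evans–Saksena reduction (Me4NBH(OAc)3, MeCN–AcOH, −30 °C), with boron bound to 2-OH, delivers hydride intramolecularly and gives the 2,4-anti diol, which is 33.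

## Further compounds
F1 | step 3 | methyl 2-diazo-3-oxopentanoate | CCC(=O)C(=[N+]=[N-])C(=O)OC
F2 | step 3 | methyl (Z)-3-(tert-butyldimethylsilyloxy)-2-diazopent-3-enoate | COC(=O)C(=[N+]=[N-])/C(O[Si](C)(C)C(C)(C)C)=C/C
F3 | step 3 | methyl 3-(tert-butyldimethylsilyloxy)-4,8-dimethyl-7-(triisopropylsilyloxy)bicyclo[3.2.1]octa-2,6-diene-2-carboxylate | COC(=O)C1=C(O[Si](C)(C)C(C)(C)C)[C@@H](C)[C@H]2C=C(O[Si](C(C)C)(C(C)C)C(C)C)[C@@H]1[C@@H]2C
F4 | step 3 | β-keto ester (ester on C13) | COC(=O)[C@H]1C(=O)[C@@H](C)[C@H]2C=C(O[Si](C(C)C)(C(C)C)C(C)C)[C@@H]1[C@@H]2C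
F5 | step 3 | 2,8-dimethyl-6-(triisopropylsilyloxy)bicyclo[3.2.1]oct-6-en-3-one | C[C@@H]1C(=O)C[C@@H]2C(O[Si](C(C)C)(C(C)C)C(C)C)=C[C@H]1[C@H]2C
F6 | step 21 | (7S)-formate, 8-alcohol | C[C@]1([C@@H](CC=C)OC(C)(C)O2)[C@@H]2C[C@H](O[Si](C(C)C)(C(C)C)C(C)C)[C@H](C)[C@@H]1[C@@H](O[Si](CC)(CC)CC)[C@@H](O)[C@@H](OC=O)/C=C(/C)I
F7 | step 21 | keto formate | C[C@]1([C@@H](CC=C)OC(C)(C)O2)[C@@H]2C[C@H](O[Si](C(C)C)(C(C)C)C(C)C)[C@H](C)[C@@H]1[C@@H](O[Si](CC)(CC)CC)C(=O)[C@@H](OC=O)/C=C(/C)I
F8 | step 21 | (7S)-acyloin | C[C@]1([C@@H](CC=C)OC(C)(C)O2)[C@@H]2C[C@H](O[Si](C(C)C)(C(C)C)C(C)C)[C@H](C)[C@@H]1[C@@H](O[Si](CC)(CC)CC)C(=O)[C@@H](O)/C=C(/C)I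
F9 | step 21 | dihydroxy ethyl ester | C[C@]1([C@@H](CC=C)OC(C)(C)O2)[C@@H]2C[C@H](O[Si](C(C)C)(C(C)C)C(C)C)[C@H](C)[C@@H]1[C@@H](O[Si](CC)(CC)CC)[C@](O)([C@@H](C)C(=O)OCC)[C@@H](O)/C=C(/C)I
F10 | step 23 | macrocyclic C4 enone | CC1(C)O[C@H]2C[C@H](O[Si](C(C)C)(C(C)C)C(C)C)[C@H](C)[C@@H]3[C@@H](O[Si](CC)(CC)CC)[C@@]4(O)[C@H](/C=C(/C)C(=O)C[C@@H](O1)[C@]32C)OC(=O)[C@@H]4C
F11 | step 23 | C4 enone 2,8,9,14-tetraol | O[C@H]1C[C@H](O[Si](C(C)C)(C(C)C)C(C)C)[C@H](C)[C@@H]2[C@@H](O)[C@@]3(O)[C@H](/C=C(/C)C(=O)C[C@@H](O)[C@]21C)OC(=O)[C@@H]3C
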